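## The problem

Target 16, 1-[5-(hydroxymethyl)-1H-pyrrol-2-yl]-16-methylheptadecan-1-one, is an N-unsubstituted pyrrole (ring atoms N1, C2, C3, C4, C5) with an acyl group on C2 (carbonyl carbon C1′, then fourteen CH2 groups and an isopropyl end) and a hydroxymethyl group on C5; C3 and C4 carry hydrogen and there is no stereocentre. The first task is the 2,5-pattern: an acyl group on C2 deactivates the ring and lets a second electrophile choose between C4 and C5, so a route that substitutes a finished pyrrole twice has no structural control over where the one-carbon unit goes. The second is the carbinol: a pyrrol-2-ylmethanol ionises at the C5–CH2–O bond under acid, or from the N1 anion when oxygen carries a leaving group, to an azafulvenium ion or azafulvene that oligomerises, so this group must travel masked and be freed last under nearly neutral conditions. The third is the chain: a 15-methylhexadecyl group on the carbonyl is not a bulk building block and has no handle other than the ketone, so it must be assembled by an sp3–sp3 coupling of an iso-C5 and a linear C12 piece and joined to the heterocyclic part at C1′. The ketone is a vinylogous amide and robust, but any route that passes through a formyl group must tell two carbonyl groups apart. The feature the plan uses is the array N1–C2–C1′(=O) next to an unsubstituted C3: opened at C2–C3 and N1–C5, C2 becomes a methylene flanked by a sulfonamide nitrogen and the ketone (a carbon acid), C3 a formyl carbon, and C4–C5 with its CH2O group the triple bond of a 4-oxygenated but-2-ynal, so N1–C5 can be made by conjugate addition and the ring closed at the carbon–carbon bond C2–C3 by aldol condensation.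

## Retrosynthesis

16 ⇒ 15. Only the O–Si bond is cut. A silyl ether is chosen over an ester or acetal because fluoride removes it near neutrality and because silanolate is a poor leaving group during the basic steps before. The precursor 15 differs only by the mask; the forward step must leave the C5–CH2–O bond intact.

15 ⇒ 8 + 11 (through 12, 13 and 14). The ring bonds N1–C5 and C2–C3 are cut and the sulfonyl group is put back on nitrogen. Cutting C2–C1′ instead leads back to substitution of a pyrrole with its C4/C5 ambiguity. Cutting both C–N bonds (ring closure at nitrogen) would need a 1,2,5-tricarbonyl chain whose 1,2-dione competes for ammonia. The chosen cut gives two acyclic pieces, the α-(sulfonylamino) ketone 8 and the four-carbon alkynal 11, and the pattern follows from their connectivity alone. The forward reaction must add nitrogen (not carbon) of 8 in 1,4-fashion to 11, close the enaminal 12 at C2–C3, lose water from 13 to give 14, and then give up the N-sulfonyl group.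

8 ⇒ 6 + 7. The bond C1′–C2′ between the carbonyl and the chain is cut (Weinreb ketone synthesis). Cutting N–CH2 instead (sulfonamide plus a chloromethyl ketone) would put two more steps on the chain-bearing material. Here the glycine-derived piece 6 is made separately and the route stays convergent. The forward step must tolerate the acidic N–H of 6 and stop at the ketone.

7 ⇐ 3 ⇒ 1 + 2. The bond between C12 and C13 of bromide 3 is cut. This is the only cut in the chain that gives two bulk chemicals, 1,12-dibromododecane 1 and the isopentyl Grignard reagent 2. A cut next to the isopropyl group would need a secondary Grignard reagent and a rarer C14 dibromide. The forward coupling must substitute only one bromide of 1.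

6 ⇒ 4 + 5. The N–CH2 bond is cut: sulfonamide 4 is alkylated with chloroacetamide 5. Both are catalogue compounds; the only demand is monoalkylation.

11 ⇒ 9 (through 10). The bond between the formyl carbon and the alkyne is cut: the lithium acetylide 10 of silyl propargyl ether 9 is formylated. The forward step must release the aldehyde without letting dimethylamine add to it.

## Roads not taken

Alternative 1: (the obvious route) Cut the exocyclic bonds C2–C1′ and C5–CH2OH. Forward: C-acylation of pyrrole A1 (as its N-metallated form) with 16-methylheptadecanoyl chloride A2 to ketone A3, then Vilsmeier–Haack formylation to aldehyde A4 and hydride reduction of the formyl group. In A3 nothing distinguishes C5 from C4, so the isomeric aldehyde A5 must be expected and separated. The formylation also runs under strongly acidic iminium conditions. A2 is not a bulk chemical, so the chain must still be built from the same C5 and C12 pieces. The route is shorter on paper, but its central selectivity is not secured by structure; in the chosen plan it is fixed by connectivity.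

Alternative 2: Cut the bond between C1′ and the chain at the alcohol oxidation level and start from the symmetric 1H-pyrrole-2,5-dicarbaldehyde A6. Forward: monoaddition of Grignard reagent 7 to give carbinol A7, then a hydrogen-transfer isomerisation (transfer-hydrogenation catalyst) that turns the secondary carbinol into the ketone and the formyl group into the hydroxymethyl group. This is the shortest route and thermodynamically sound. But the 2,5-pattern is bought, not made. Mono- versus bis-addition is only statistical once N1 is deprotonated. A7 is an ionisable pyrrolyl carbinol. The isomerisation has to outrun ester formation between aldehyde and alcohol and a disproportionation equilibrium. Two unsecured selectivities stand against one secured ring construction.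

Alternative 3: Regard 16 as an isomer of the pyridine N-oxide A8, in which C1′ and C2–C5 of the target are the ring carbons C2–C6 of the pyridine and the ketone oxygen is the N-oxide oxygen. A8 would be reached by lateral alkylation of a picolyl alcohol with bromide 3 and N-oxidation. Forward: photochemical ring contraction (oxaziridine, 1,2-oxazepine, 2-acylpyrrole), the known behaviour of 2,6-dialkylpyridine N-oxides, helped by a divalent copper salt. This is the most economical idea in steps. But the oxygen can walk to either α-carbon, and nothing in A8 distinguishes the chain-bearing carbon from the one carrying CH2OH, so the isomer A9 is expected alongside the target. Deoxygenation and 3-hydroxypyridine formation also compete. The chosen plan needs more steps but no selectivity left to chance.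

Key step: step 5

Remark: 16 has no stereocentre or double-bond geometry; 12 is expected as an E/Z mixture and 13 as racemic diastereomers, so their SMILES carry no stereodescriptors.

## Route

Step 1
Reactants: 1 1,12-dibromododecane; 2 (3-methylbutyl)magnesium bromide
Product: 3 1-bromo-15-methylhexadecane
Conditions: 2 (1.0 equiv) added slowly to 1 (3 equiv), Li2CuCl4 (3 mol %), THF, −10 °C to rt; excess 1 recovered by distillation
Reagents that add atoms: none
Why: Kochi-type copper-catalysed sp3–sp3 coupling of a primary alkyl bromide with a primary Grignard reagent; the threefold excess of 1 should make substitution of one bromide the main course, and 3 should be separable by distillation from 1 and from the doubly coupled alkane.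

Step 2
Reactants: 4 4-methylbenzenesulfonamide; 5 2-chloro-N-methoxy-N-methylacetamide
Product: 6 N-methoxy-N-methyl-2-{[(4-methylphenyl)sulfonyl]amino}acetamide
Conditions: 4 (3 equiv), K2CO3 (1.5 equiv), NaI (10 mol %), MeCN, 60 °C
Reagents that add atoms: none
Why: SN2 N-alkylation of the sulfonamide anion with iodide catalysis (Finkelstein exchange); the excess of cheap 4 suppresses a second alkylation, and the N-methoxy-N-methylamide is inert to carbonate.

Step 3
Reactants: 3 1-bromo-15-methylhexadecane; 6 N-methoxy-N-methyl-2-{[(4-methylphenyl)sulfonyl]amino}acetamide
Product: 8 4-methyl-N-(17-methyl-2-oxooctadecyl)benzenesulfonamide, via (15-methylhexadecyl)magnesium bromide 7 (not isolated)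
Conditions: 3, Mg, I2 (cat.), THF, 45 °C; separately 6 (1.3 equiv), i-PrMgCl (1.3 equiv), THF, −20 °C; then 7, 0 °C to rt; aq. NH4Cl
Reagents that add atoms: none
Why: Weinreb ketone synthesis: insertion of Mg gives 7; the acidic N–H of 6 is first removed with i-PrMgCl so that 7 is not used up as a base, and addition to the N-methoxy-N-methylamide stops at the ketone level because the chelated adduct collapses only on work-up.

Step 4
Reactants: 9 tert-butyldimethyl(prop-2-yn-1-yloxy)silane
Product: 11 4-{[tert-butyl(dimethyl)silyl]oxy}but-2-ynal, via lithium acetylide 10 (not isolated)
Conditions: n-BuLi (1.05 equiv), THF, −78 °C; DMF (1.5 equiv), −78 to 0 °C; inverse quench into cold aq. KH2PO4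
Reagents that add atoms: N,N-dimethylformamide, CN(C)C=O
Why: Deprotonation of the terminal alkyne and formylation of the lithium acetylide 10 with DMF; the inverse quench into phosphate buffer releases the aldehyde while the liberated dimethylamine stays protonated and cannot add to the alkynal.

Step 5
Reactants: 8 4-methyl-N-(17-methyl-2-oxooctadecyl)benzenesulfonamide; 11 4-{[tert-butyl(dimethyl)silyl]oxy}but-2-ynal
Product: 15 1-[5-({[tert-butyl(dimethyl)silyl]oxy}methyl)-1H-pyrrol-2-yl]-16-methylheptadecan-1-one, via N-sulfonyl enaminal 12 (not isolated), via 3-hydroxy-2,3-dihydropyrrole 13 (not isolated), via N-tosylpyrrole 14 (not isolated)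
Conditions: 8, DBU (1.2 equiv), THF, 0 °C; 11 (1.2 equiv) added dropwise, 0 °C to rt; then LiOH·H2O (4 equiv), t-BuOH/H2O, 40 °C
Reagents that add atoms: none
Why: Kenner-type pyrrole annulation run at the alkyne oxidation level: DBU ionises the sulfonamide N–H of 8 (far more acidic than either α-C–H), and the sulfonamide anion adds 1,4 to alkynal 11, forming N1–C5 and giving the push–pull enaminal 12, whose E and Z isomers interconvert. The ketone enolate at the nitrogen-bearing methylene of 12 then attacks the formyl carbon in a 5-exo-trig (enolexo) aldol that closes the ring at C2–C3 (13), and E1cB loss of water across C2–C3 aromatises it to N-tosylpyrrole 14. The closest known reaction type is the Kenner synthesis of pyrrole-2-carbonyl compounds from N-sulfonyl α-amino carbonyl compounds and enones or enals, together with its alkynone variants in which the dehydration already delivers the aromatic ring. No stereocentre remains, since the two transient ones in 13 are erased by the dehydration. N- versus C-addition is secured by the sulfonamide acidity, 1,4- versus 1,2-addition by the fact that a sulfonamide cannot form an imine and its hemiaminal reverts, and the direction of closure by the fact that the formyl group of 12 has no α-hydrogen and only the N–CH2 enolate reaches it through a five-membered transition state (the chain-side enolate would need a seven-membered one). The Knorr-type closure from C4 onto the ketone is suppressed under base with the nitrogen lone pair tied up by the sulfonyl group. The substitution pattern is fixed by connectivity: nitrogen is bonded to the carbon that carries CH2OSi (C5) and to the carbon that carries the acyl group (C2). Aqueous LiOH added to the same flask then cleaves the crowded N–S bond of the acyl-activated N-sulfonylpyrrole (hydroxide attacks sulfur, the 2-acylpyrrolide leaves) without touching the silyl ether, which should give 15.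

Step 6
Reactants: 15 1-[5-({[tert-butyl(dimethyl)silyl]oxy}methyl)-1H-pyrrol-2-yl]-16-methylheptadecan-1-one
Product: 16 1-[5-(hydroxymethyl)-1H-pyrrol-2-yl]-16-methylheptadecan-1-one
Conditions: TBAF (1.2 equiv), AcOH (1.2 equiv), THF, 0 °C to rt
Reagents that add atoms: none
Why: Fluoride-induced cleavage of the Si–O bond, driven by the strong Si–F bond; buffering with AcOH keeps N1 protonated so that the pyrrolide/azafulvene pathway is not opened, and the vinylogous-amide ketone is inert.

## Compound list

1 | 1,12-dibromododecane | BrCCCCCCCCCCCCBr | starting material
2 | (3-methylbutyl)magnesium bromide (isopentylmagnesium bromide) | CC(C)CC[Mg]Br | starting material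
3 | 1-bromo-15-methylhexadecane | CC(C)CCCCCCCCCCCCCCBr | intermediate
4 | 4-methylbenzenesulfonamide | Cc1ccc(cc1)S(N)(=O)=O | starting material
5 | 2-chloro-N-methoxy-N-methylacetamide | CON(C)C(=O)CCl | starting material
6 | N-methoxy-N-methyl-2-{[(4-methylphenyl)sulfonyl]amino}acetamide | CON(C)C(=O)CNS(=O)(=O)c1ccc(C)cc1 | intermediate
7 | (15-methylhexadecyl)magnesium bromide | CC(C)CCCCCCCCCCCCCC[Mg]Br | intermediate (not isolated)
8 | 4-methyl-N-(17-methyl-2-oxooctadecyl)benzenesulfonamide | CC(C)CCCCCCCCCCCCCCC(=O)CNS(=O)(=O)c1ccc(C)cc1 | intermediate
9 | tert-butyldimethyl(prop-2-yn-1-yloxy)silane | C#CCO[Si](C)(C)C(C)(C)C | starting material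
10 | (3-{[tert-butyl(dimethyl)silyl]oxy}prop-1-yn-1-yl)lithium | [Li]C#CCO[Si](C)(C)C(C)(C)C | intermediate (not isolated)
11 | 4-{[tert-butyl(dimethyl)silyl]oxy}but-2-ynal | O=CC#CCO[Si](C)(C)C(C)(C)C | intermediate
12 | N-(1-{[tert-butyl(dimethyl)silyl]oxy}-4-oxobut-2-en-2-yl)-4-methyl-N-(17-methyl-2-oxooctadecyl)benzenesulfonamide (E/Z mixture) | CC(C)CCCCCCCCCCCCCCC(=O)CN(C(=CC=O)CO[Si](C)(C)C(C)(C)C)S(=O)(=O)c1ccc(C)cc1 | intermediate (not isolated)
13 | 1-[5-({[tert-butyl(dimethyl)silyl]oxy}methyl)-3-hydroxy-1-(4-methylbenzenesulfonyl)-2,3-dihydro-1H-pyrrol-2-yl]-16-methylheptadecan-1-one (racemic diastereomers) | CC(C)CCCCCCCCCCCCCCC(=O)C1C(O)C=C(CO[Si](C)(C)C(C)(C)C)N1S(=O)(=O)c2ccc(C)cc2 | intermediate (not isolated)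
14 | 1-[5-({[tert-butyl(dimethyl)silyl]oxy}methyl)-1-(4-methylbenzenesulfonyl)-1H-pyrrol-2-yl]-16-methylheptadecan-1-one | CC(C)CCCCCCCCCCCCCCC(=O)c1ccc(CO[Si](C)(C)C(C)(C)C)n1S(=O)(=O)c2ccc(C)cc2 | intermediate (not isolated)
15 | 1-[5-({[tert-butyl(dimethyl)silyl]oxy}methyl)-1H-pyrrol-2-yl]-16-methylheptadecan-1-one | CC(C)CCCCCCCCCCCCCCC(=O)c1ccc(CO[Si](C)(C)C(C)(C)C)[nH]1 | intermediate
16 | 1-[5-(hydroxymethyl)-1H-pyrrol-2-yl]-16-methylheptadecan-1-one | CC(C)CCCCCCCCCCCCCCC(=O)c1ccc(CO)[nH]1 | target

## Step count and risks

Total: 6 steps. Longest linear sequence: 4 steps (1 → 3 → 5 → 6, counted from 1 and 2); steps 2 and 4 are side branches.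

Step 5 (key step). The most likely failure is base-induced propargyl–allenyl isomerisation and oligomerisation of alkynal 11 before the sulfonamide has added. Its CH2O protons are activated through the triple bond by the formyl group, and DBU is itself a nucleophile toward ynals. A second failure is stalling at carbinol 13, with retro-aldol in place of dehydration. The fallback gives up the ring construction and uses a purchased pyrrole. It sets out from bromide 3: its Grignard reagent 7, made as in step 3, is added to the sodium salt (NaH) of 1H-pyrrole-2,5-dicarbaldehyde F1 to give the carbinol 5-(1-hydroxy-16-methylheptadecyl)-1H-pyrrole-2-carbaldehyde F2. MnO2 oxidises the pyrrolyl carbinol to 5-(16-methylheptadecanoyl)-1H-pyrrole-2-carbaldehyde F3, and NaBH4 at low temperature reduces only the formyl group. The fallback returns to the route at 16.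

Step 3. The most likely failure is incomplete addition: the N-magnesiated amide is a poor, partly insoluble electrophile, and a long-chain Grignard reagent may act as a base or couple with unreacted 3 during its formation. The fallback moves the C–N bond formation behind the C–C bond formation. It sets out from 7, which is added to chloroacetamide 5 to give 1-chloro-17-methyloctadecan-2-one F4; this alkylates an excess of sulfonamide 4 (K2CO3, NaI). It returns to the route at 8.

Step 1. The most likely failure is substitution at both ends of 1 and a tedious separation of 3 from the excess dibromide, because the two bromides of 1 react independently. The fallback differentiates the chain ends by function instead of by statistics. It sets out from 2: two equivalents are coupled (Li2CuCl4) with 12-bromododecan-1-ol F5 to give 15-methylhexadecan-1-ol F6, which an Appel bromination (CBr4, PPh3) converts to the bromide. It returns to the route at 3.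

Step 6. The most likely failure is expulsion of the silanolate from C5–CH2 through the pyrrolide anion if the fluoride medium turns basic, followed by oligomerisation of the azafulvene. The fallback reverses the order of the two unmaskings, so the silyl ether is cleaved while N1 is still sulfonylated and cannot form the anion. It sets out from 14, isolated by omitting the hydroxide treatment in step 5. HF·pyridine gives 1-[5-(hydroxymethyl)-1-(4-methylbenzenesulfonyl)-1H-pyrrol-2-yl]-16-methylheptadecan-1-one F7, whose N–S bond is then cleaved with aqueous LiOH; here the leaving group on carbon would be hydroxide, which does not ionise. It returns to the route at 16.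

## Further compounds

F1 | step 5 | 1H-pyrrole-2,5-dicarbaldehyde | O=Cc1ccc(C=O)[nH]1
F2 | step 5 | 5-(1-hydroxy-16-methylheptadecyl)-1H-pyrrole-2-carbaldehyde (racemic) | CC(C)CCCCCCCCCCCCCCC(O)c1ccc(C=O)[nH]1
F3 | step 5 | 5-(16-methylheptadecanoyl)-1H-pyrrole-2-carbaldehyde | CC(C)CCCCCCCCCCCCCCC(=O)c1ccc(C=O)[nH]1
F4 | step 3 | 1-chloro-17-methyloctadecan-2-one | CC(C)CCCCCCCCCCCCCCC(=O)CCl
F5 | step 1 | 12-bromododecan-1-ol | OCCCCCCCCCCCCBr
F6 | step 1 | 15-methylhexadecan-1-ol | CC(C)CCCCCCCCCCCCCCO
F7 | step 6 | 1-[5-(hydroxymethyl)-1-(4-methylbenzenesulfonyl)-1H-pyrrol-2-yl]-16-methylheptadecan-1-one | CC(C)CCCCCCCCCCCCCCC(=O)c1ccc(CO)n1S(=O)(=O)c2ccc(C)cc2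
A1 | alternative 1 | 1H-pyrrole | c1cc[nH]c1
A2 | alternative 1 | 16-methylheptadecanoyl chloride | CC(C)CCCCCCCCCCCCCCC(=O)Cl
A3 | alternative 1 | 16-methyl-1-(1H-pyrrol-2-yl)heptadecan-1-one | CC(C)CCCCCCCCCCCCCCC(=O)c1ccc[nH]1
A4 | alternative 1 | 5-(16-methylheptadecanoyl)-1H-pyrrole-2-carbaldehyde | CC(C)CCCCCCCCCCCCCCC(=O)c1ccc(C=O)[nH]1
A5 | alternative 1 | 5-(16-methylheptadecanoyl)-1H-pyrrole-3-carbaldehyde | CC(C)CCCCCCCCCCCCCCC(=O)c1cc(C=O)c[nH]1
A6 | alternative 2 | 1H-pyrrole-2,5-dicarbaldehyde | O=Cc1ccc(C=O)[nH]1
A7 | alternative 2 | 5-(1-hydroxy-16-methylheptadecyl)-1H-pyrrole-2-carbaldehyde (racemic) | CC(C)CCCCCCCCCCCCCCC(O)c1ccc(C=O)[nH]1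
A8 | alternative 3 | [6-(15-methylhexadecyl)-1-oxidopyridin-1-ium-2-yl]methanol | CC(C)CCCCCCCCCCCCCCc1cccc(CO)[n+]1[O-]
A9 | alternative 3 | 2-hydroxy-1-[5-(15-methylhexadecyl)-1H-pyrrol-2-yl]ethan-1-one | CC(C)CCCCCCCCCCCCCCc1ccc(C(=O)CO)[nH]1
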